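**Plan**
- Retrosynthesis cuts, in this order: the seven-membered ester C(=O)–O bond of the depsidone, the diaryl ether O–C bond to ring A (the benzoic acid ring), the C–CH2OH bond on ring B, and last the CH2–O bond of the five-membered lactone on ring B.
- Enabling feature: on ring B the ether oxygen and the chelated phenol oxygen are para to each other, so ring B is a masked hydroquinone. In its 1,4-benzoquinone the lactone CH2 is a C-methyl group vinylogous to one quinone carbonyl and next to the carboxyl-bearing carbon. Tautomerisation to the o-quinone methide and carboxylate addition to the methylene close the lactone and free the phenol needed for the ether bond.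
- Forward: ring B phthalide hydroquinone from methyl orsellinate (steps 1–4), then hydroxymethylation and acetonide (steps 5–6). Ring A is built as a 2-fluoroisophthalate from 3-fluoro-5-methylphenol (steps 7–10).
- Union: SNAr diaryl ether (step 11), debenzylation (step 12), seven-membered lactonisation (step 13), global acid deprotection (step 14).
- Stereochemistry: the target has no stereocentre and no stereogenic double bond, so none has to be set.

Key step: step 4

Remark: methyl orsellinate (1) and 3-fluoro-5-methylphenol (11) are assumed to be commercially available. The CH2OH carbon is added only after step 4, because a CH2OH group on the quinone would itself tautomerise.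

**Step 1**
Reactants: 1 methyl 2,4-dihydroxy-6-methylbenzoate (methyl orsellinate)
Product: 2 methyl 4-(benzyloxy)-2-hydroxy-6-methylbenzoate
Conditions: BnBr (1.05 equiv), K2CO3, acetone, reflux
Reagents that add atoms: benzyl bromide BrCc1ccccc1
Why: Williamson etherification; the 2-OH is hydrogen-bonded to the ester carbonyl, so only the free, more acidic 4-OH should be alkylated.

**Step 2**
Reactants: 2 methyl 4-(benzyloxy)-2-hydroxy-6-methylbenzoate
Product: 3 4-(benzyloxy)-2-hydroxy-6-methylbenzoic acid
Conditions: KOH, DMSO/H2O, 90 °C; then HCl, 0 °C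
Reagents that add atoms: potassium hydroxide [K+].[OH-]
Why: Saponification of a hindered, chelated benzoate in aqueous DMSO; the benzyl ether is inert and cold acidification limits decarboxylation.

**Step 3**
Reactants: 3 4-(benzyloxy)-2-hydroxy-6-methylbenzoic acid
Product: 5 4-(benzyloxy)-3,6-dihydroxy-2-methylbenzoic acid, via aryl sulfate 4 (not isolated)
Conditions: K2S2O8 (1.1 equiv), 2 M NaOH, 0 °C → rt; then HCl, 60 °C
Reagents that add atoms: potassium peroxodisulfate [K+].[K+].[O-]S(=O)(=O)OOS(=O)(=O)[O-]
Why: Elbs persulfate oxidation (the reaction class that turns salicylic acid into gentisic acid); the phenoxide attacks a peroxide oxygen through its only free para carbon, and acid hydrolysis of the aryl sulfate should give the hydroquinone.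

**Step 4**
Reactants: 5 4-(benzyloxy)-3,6-dihydroxy-2-methylbenzoic acid
Product: 8 5-(benzyloxy)-4,7-dihydroxy-2-benzofuran-1(3H)-one, via quinone acid 6 (not isolated), via quinone methide 7 (not isolated)
Conditions: PhI(OAc)2 (1.0 equiv), MeCN, 0 °C; then Et3N (3.2 equiv), degassed, 0 °C → rt, high dilution; aq. Na2S2O4/dilute HCl work-up
Reagents that add atoms: none
Why: Proposed new method: PhI(OAc)2 dehydrogenates hydroquinone 5 to quinone acid 6, whose C-methyl group is the gamma position of the enone made of the C-6 carbonyl and the ring C=C and is further acidified by the neighbouring carboxyl, so the Et3N/Et3NH+ pair should shuttle a methyl proton to the C-6 carbonyl oxygen to give o-quinone methide 7; the carboxylate oxygen then adds to the exocyclic CH2 and the ring re-aromatises, which forms the CH2–O bond and makes the sequence irreversible. The closest known reaction types are the amine-induced tautomerisation of alkyl-1,4-benzoquinones to o-quinone methides with capture by oxygen nucleophiles and the lactonisation of o-carboxybenzyl cations to phthalides; the new element is intramolecular carboxylate capture to a five-membered lactone. The closure is formally 5-endo-trig at the methylene carbon, made feasible by the benzyl-cation character of that carbon and by rotation of the carboxylate out of the ring plane; no stereocentre is formed. Site selectivity comes from the substrate: the only other quinone position carries hydrogen, not an alkyl group, and the benzyloxy group makes it the alpha carbon of a vinylogous ester, unreactive to nucleophiles. The step needs selectivity against over-oxidation, since quinone 6 could oxidise product 8 by hydroquinone–quinone exchange; one equivalent of oxidant, dilution and a reductive work-up should secure it. The step also frees the C-4 phenol for the later ether bond, while the C-7 phenol stays hydrogen-bonded to the new lactone carbonyl.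

**Step 5**
Reactants: 8 5-(benzyloxy)-4,7-dihydroxy-2-benzofuran-1(3H)-one
Product: 9 5-(benzyloxy)-4,7-dihydroxy-6-(hydroxymethyl)-2-benzofuran-1(3H)-one
Conditions: 37% aq. CH2O, K2CO3, H2O/1,4-dioxane, Na2S2O4 (trace), argon, rt → 40 °C; then dilute HCl
Reagents that add atoms: formaldehyde C=O
Why: Lederer–Manasse hydroxymethylation; the C-7 phenoxide attacks formaldehyde through C-6, the only unsubstituted ring carbon, so neither a regioisomer nor a diarylmethane can form.

**Step 6**
Reactants: 9 5-(benzyloxy)-4,7-dihydroxy-6-(hydroxymethyl)-2-benzofuran-1(3H)-one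
Product: 10 isopropylidene acetal of 9 (2,2-dimethyl-4H-1,3-dioxine ring across O-7 and the C-6 CH2O; C-4 OH free)
Conditions: 2,2-dimethoxypropane, PPTS (cat.), acetone, rt
Reagents that add atoms: 2,2-dimethoxypropane COC(C)(C)OC
Why: Acid-catalysed transacetalisation (acetonide of a saligenin-type 1,3-diol); only the C-7 phenol/C-6 CH2OH pair can form the six-membered acetal, which should leave C-4 OH as the single free hydroxyl.

**Step 7**
Reactants: 11 3-fluoro-5-methylphenol
Product: 12 1-fluoro-3-(methoxymethoxy)-5-methylbenzene
Conditions: MOMCl, i-Pr2NEt, CH2Cl2, 0 °C → rt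
Reagents that add atoms: chloromethyl methyl ether COCCl
Why: O-alkylation of the phenol to a methoxymethyl ether, which protects it and serves as a directing group for the next step.

**Step 8**
Reactants: 12 1-fluoro-3-(methoxymethoxy)-5-methylbenzene
Product: 14 tert-butyl 2-fluoro-6-(methoxymethoxy)-4-methylbenzoate, via aryllithium 13 (not isolated)
Conditions: n-BuLi, THF, −78 °C; then Boc2O, −78 °C → rt
Reagents that add atoms: di-tert-butyl dicarbonate CC(C)(C)OC(=O)OC(=O)OC(C)(C)C
Why: Directed ortho-metalation at the C–H flanked by fluorine and the MOM ether (the doubly activated site), then acylation of the aryllithium by Boc2O to the tert-butyl ester; the low temperature suppresses aryne formation by LiF loss.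

**Step 9**
Reactants: 14 tert-butyl 2-fluoro-6-(methoxymethoxy)-4-methylbenzoate
Product: 15 tert-butyl 3-bromo-2-fluoro-6-(methoxymethoxy)-4-methylbenzoate
Conditions: NBS, MeCN, 0 °C → rt
Reagents that add atoms: N-bromosuccinimide O=C1CCC(=O)N1Br
Why: Electrophilic aromatic bromination, which should go para to the alkoxy group (the position between fluorine and methyl) rather than to the more hindered ortho position.

**Step 10**
Reactants: 15 tert-butyl 3-bromo-2-fluoro-6-(methoxymethoxy)-4-methylbenzoate
Product: 16 1-benzyl 3-tert-butyl 2-fluoro-4-(methoxymethoxy)-6-methylbenzene-1,3-dicarboxylate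
Conditions: CO (1 atm), BnOH, Pd(OAc)2 (cat.), Xantphos (cat.), Et3N, toluene, 90 °C
Reagents that add atoms: carbon monoxide [C-]#[O+]; benzyl alcohol OCc1ccccc1
Why: Palladium-catalysed alkoxycarbonylation of an aryl bromide (oxidative addition, CO insertion, alcoholysis of the acylpalladium); this gives the second ester, orthogonal to the tert-butyl ester.

**Step 11**
Reactants: 10 isopropylidene acetal of 9; 16 1-benzyl 3-tert-butyl 2-fluoro-4-(methoxymethoxy)-6-methylbenzene-1,3-dicarboxylate
Product: 17 diaryl ether (ring A diester joined through its C-2 to O-4 of ring B)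
Conditions: Cs2CO3, DMF, 70 °C
Reagents that add atoms: none
Why: SNAr through a Meisenheimer adduct stabilised by the two esters ortho to fluorine; 10 has a single free phenol and 16 a single leaving group, so only one ether can form.

**Step 12**
Reactants: 17 diaryl ether
Product: 18 hydroxy acid (ring A C-1 CO2H and ring B C-5 OH free)
Conditions: H2 (1 atm), 10% Pd/C, EtOAc, rt
Reagents that add atoms: none
Why: Hydrogenolysis of the benzyl ether and the benzyl ester; the acetonide, MOM ether, tert-butyl ester and lactone should be inert under these neutral conditions.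

**Step 13**
Reactants: 18 hydroxy acid
Product: 19 protected depsidone (tert-butyl ester, MOM ether, acetonide)
Conditions: DCC, DMAP (cat.), CH2Cl2 (high dilution), rt
Reagents that add atoms: none
Why: Carbodiimide (Steglich-type) lactonisation, the usual closure of the depsidone seven-membered ring from a 2-aryloxybenzoic acid; one free phenol and one free acid allow a single lactone, and the near-neutral medium should avoid Smiles migration of the activated aryl group to the neighbouring oxygen.

**Step 14**
Reactants: 19 protected depsidone
Product: 20 Conneotricone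
Conditions: TFA/CH2Cl2 (1:1), H2O (5 equiv), 0 °C → rt
Reagents that add atoms: none
Why: Acidolysis; the tert-butyl ester (loss of 2-methylpropene), the MOM ether and the isopropylidene acetal should all be cleaved, while the aryl ester, the lactone and the diaryl ether are acid-stable.

**Compound list**
1 | methyl 2,4-dihydroxy-6-methylbenzoate (methyl orsellinate) | COC(=O)c1c(C)cc(O)cc1O | starting material
2 | methyl 4-(benzyloxy)-2-hydroxy-6-methylbenzoate | COC(=O)c1c(C)cc(OCc2ccccc2)cc1O | intermediate
3 | 4-(benzyloxy)-2-hydroxy-6-methylbenzoic acid | Cc1cc(OCc2ccccc2)cc(O)c1C(=O)O | intermediate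
4 | 4-(benzyloxy)-6-hydroxy-2-methyl-3-(sulfooxy)benzoic acid (aryl sulfate, present as its salt, drawn as the acid) | Cc1c(OS(=O)(=O)O)c(OCc2ccccc2)cc(O)c1C(=O)O | intermediate
5 | 4-(benzyloxy)-3,6-dihydroxy-2-methylbenzoic acid | Cc1c(O)c(OCc2ccccc2)cc(O)c1C(=O)O | intermediate
6 | 4-(benzyloxy)-2-methyl-3,6-dioxocyclohexa-1,4-diene-1-carboxylic acid (quinone acid) | CC1=C(C(=O)O)C(=O)C=C(OCc2ccccc2)C1=O | intermediate
7 | 4-(benzyloxy)-6-hydroxy-2-methylidene-3-oxocyclohexa-1(6),4-diene-1-carboxylic acid (o-quinone methide) | C=C1C(=O)C(OCc2ccccc2)=CC(O)=C1C(=O)O | intermediate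
8 | 5-(benzyloxy)-4,7-dihydroxy-2-benzofuran-1(3H)-one | O=C1OCc2c(O)c(OCc3ccccc3)cc(O)c21 | intermediate
9 | 5-(benzyloxy)-4,7-dihydroxy-6-(hydroxymethyl)-2-benzofuran-1(3H)-one | O=C1OCc2c(O)c(OCc3ccccc3)c(CO)c(O)c21 | intermediate
10 | isopropylidene acetal of 9 (2,2-dimethyl-4H-1,3-dioxine ring across O-7 and the C-6 CH2O; C-4 OH free) | O=C1OCc2c(O)c(OCc3ccccc3)c3COC(C)(C)Oc3c21 | intermediate
11 | 3-fluoro-5-methylphenol | Cc1cc(O)cc(F)c1 | starting material
12 | 1-fluoro-3-(methoxymethoxy)-5-methylbenzene | COCOc1cc(C)cc(F)c1 | intermediate
13 | [2-fluoro-6-(methoxymethoxy)-4-methylphenyl]lithium | COCOc1cc(C)cc(F)c1[Li] | intermediate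
14 | tert-butyl 2-fluoro-6-(methoxymethoxy)-4-methylbenzoate | COCOc1cc(C)cc(F)c1C(=O)OC(C)(C)C | intermediate
15 | tert-butyl 3-bromo-2-fluoro-6-(methoxymethoxy)-4-methylbenzoate | COCOc1cc(C)c(Br)c(F)c1C(=O)OC(C)(C)C | intermediate
16 | 1-benzyl 3-tert-butyl 2-fluoro-4-(methoxymethoxy)-6-methylbenzene-1,3-dicarboxylate | COCOc1cc(C)c(C(=O)OCc2ccccc2)c(F)c1C(=O)OC(C)(C)C | intermediate
17 | diaryl ether: 1-benzyl 3-tert-butyl 4-(methoxymethoxy)-6-methylbenzene-1,3-dicarboxylate carrying at C-2 the O-4 aryloxy group of 10 | COCOc1cc(C)c(C(=O)OCc2ccccc2)c(Oc2c(OCc3ccccc3)c3COC(C)(C)Oc3c3C(=O)OCc23)c1C(=O)OC(C)(C)C | intermediate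
18 | hydroxy acid: 3-(tert-butoxycarbonyl)-4-(methoxymethoxy)-6-methyl-2-aryloxybenzoic acid, ring B with free C-5 OH and intact acetonide | COCOc1cc(C)c(C(=O)O)c(Oc2c(O)c3COC(C)(C)Oc3c3C(=O)OCc23)c1C(=O)OC(C)(C)C | intermediate
19 | protected depsidone (ring A tert-butyl ester and MOM ether; ring B acetonide across the phenol and the CH2OH) | Cc1cc(OCOC)c(C(=O)OC(C)(C)C)c2c1C(=O)Oc1c3COC(C)(C)Oc3c3C(=O)OCc3c1O2 | intermediate
20 | Conneotricone | Cc1cc(O)c(C(=O)O)c2c1C(=O)Oc1c(CO)c(O)c3c(c1O2)COC3=O | target

**Step count and risks**
Total steps: 14. Longest linear sequence: 10 steps (steps 1–6 and 11–14, from methyl orsellinate); the ring A branch is 4 steps (7–10).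

Steps most likely to fail:

1. Step 4 (Proposed new method). The tautomerisation may be too slow at a simple C-methyl group, the quinone methide may dimerise, or hydroquinone–quinone exchange between 6 and 8 may over-oxidise the product. Fallback (known chemistry), from 5 back to 8: MOMCl/NaH in DMF would give methoxymethyl 4-(benzyloxy)-3,6-bis(methoxymethoxy)-2-methylbenzoate F1. LiOH in aqueous THF would cleave the methoxymethyl ester to 4-(benzyloxy)-3,6-bis(methoxymethoxy)-2-methylbenzoic acid F2. Carboxylate-directed benzylic C–H lactonisation, a known reaction type of 2-methylbenzoic acids (Pd(OAc)2, mono-N-protected amino acid ligand, O2), would close the same CH2–O bond to give 5-(benzyloxy)-4,7-bis(methoxymethoxy)-2-benzofuran-1(3H)-one F3. Aqueous HCl in THF would remove both MOM groups and return the route at 8.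

2. Step 11. The substitution may stall, because both esters flanking fluorine are twisted out of conjugation by their other ortho neighbours and both partners are hindered. Fallback, from 15 back to 18, using an aldehyde as the activating group: i-PrMgCl·LiCl (THF, −20 °C) would convert 15 into [3-(tert-butoxycarbonyl)-2-fluoro-4-(methoxymethoxy)-6-methylphenyl]magnesium chloride F5 (not isolated). DMF would then give tert-butyl 2-fluoro-3-formyl-6-(methoxymethoxy)-4-methylbenzoate F6. SNAr of this much more electrophilic fluoride with 10 (K2CO3, DMF, 40 °C) would give the diaryl ether aldehyde F7. Pinnick oxidation (NaClO2, NaH2PO4, 2-methyl-2-butene) would give the diaryl ether acid F8, still carrying the ring B benzyl ether. Hydrogenolysis (H2, Pd/C) would return the route at 18.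

3. Step 5. C-attack of the chelated, carbonyl-conjugated phenoxide on formaldehyde may be slow, and the hydroquinone may air-oxidise in base. Fallback, from 8 back to 9: ortho-formylation with MgCl2/Et3N/paraformaldehyde (MeCN, reflux, argon), which delivers the electrophile on magnesium phenoxide, would give 5-(benzyloxy)-6-formyl-4,7-dihydroxy-2-benzofuran-1(3H)-one F4. NaBH4 (THF/MeOH, 0 °C) would reduce the aldehyde without touching the lactone and return the route at 9.

**Further compounds**
F1 | step 4 | methoxymethyl 4-(benzyloxy)-3,6-bis(methoxymethoxy)-2-methylbenzoate | COCOC(=O)c1c(C)c(OCOC)c(OCc2ccccc2)cc1OCOC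
F2 | step 4 | 4-(benzyloxy)-3,6-bis(methoxymethoxy)-2-methylbenzoic acid | Cc1c(OCOC)c(OCc2ccccc2)cc(OCOC)c1C(=O)O
F3 | step 4 | 5-(benzyloxy)-4,7-bis(methoxymethoxy)-2-benzofuran-1(3H)-one | O=C1OCc2c(OCOC)c(OCc3ccccc3)cc(OCOC)c21
F4 | step 5 | 5-(benzyloxy)-6-formyl-4,7-dihydroxy-2-benzofuran-1(3H)-one | O=Cc1c(O)c2C(=O)OCc2c(O)c1OCc1ccccc1
F5 | step 11 | [3-(tert-butoxycarbonyl)-2-fluoro-4-(methoxymethoxy)-6-methylphenyl]magnesium chloride | COCOc1cc(C)c([Mg]Cl)c(F)c1C(=O)OC(C)(C)C
F6 | step 11 | tert-butyl 2-fluoro-3-formyl-6-(methoxymethoxy)-4-methylbenzoate | COCOc1cc(C)c(C=O)c(F)c1C(=O)OC(C)(C)C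
F7 | step 11 | diaryl ether aldehyde: tert-butyl 3-formyl-6-(methoxymethoxy)-4-methylbenzoate carrying at C-2 the O-4 aryloxy group of 10 | COCOc1cc(C)c(C=O)c(Oc2c(OCc3ccccc3)c3COC(C)(C)Oc3c3C(=O)OCc23)c1C(=O)OC(C)(C)C
F8 | step 11 | diaryl ether acid: 3-(tert-butoxycarbonyl)-4-(methoxymethoxy)-6-methylbenzoic acid carrying at C-2 the O-4 aryloxy group of 10, ring B benzyl ether intact | COCOc1cc(C)c(C(=O)O)c(Oc2c(OCc3ccccc3)c3COC(C)(C)Oc3c3C(=O)OCc23)c1C(=O)OC(C)(C)C
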